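Which flask holds the most target at 12 h: alpha at 25 °C, zeta at 50 °C, or epsilon, warmed at 8.0 h?

| setting | ochre | amber | alpha | zeta | epsilon |
|---|---|---|---|---|---|
| substrate | 0.14 M | 0.22 M | 0.10 M | 0.10 M | 0.10 M |
| temperature | 20 °C | 38 °C | 25 °C | 50 °C |  |
| remark | run made earlier | run made earlier |  |  | at 25 °C until 8.0 h, from then on at 50 °C |
| time |  |  | 12 h | 12 h | 12 h |

- ochre (time / h: target / %, substrate / %): 0.833: 0, 100; 1.33: 0, 96; 2.00: 0, 96; 4.00: 0, 93; 6.00: 0, 97; 10.0: 0, 89
- amber (time / h: target / %, substrate / %): 0.333: 3, 96; 1.00: 3, 80; 1.50: 4, 74; 2.50: 7, 59; 4.00: 13, 44; 5.00: 19, 39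

(standard deviation of a reading: 1.5 percentage points)

- the earlier runs were read with a standard deviation of 1.5 percentage points
- a reading or a percentage of target counts all its forms, free or not

* the flask with the highest amount of target, in percent of the substrate charged ("all alike" if they lie within 1.5 percentage points) (alpha / zeta / epsilon / all alike)
* final target, as a percentage of the substrate charged, in alpha
* final target, as a percentage of the substrate charged, in zeta
* final target, as a percentage of the substrate charged, in epsilon

The ochre run has 89 % of its substrate at 10.0 h, which reads as a first-order constant of 0.0117 h⁻¹. The amber run has 39 % at 5.00 h, so its constant is 0.188 h⁻¹. Together these two readings put an activation energy of 117 kJ mol⁻¹ on the loss of substrate, which gives 0.0261 h⁻¹ at 25 °C and 1.01 h⁻¹ at 50 °C.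

Amber has lost 61.0 % of its substrate by 5.00 h but shows 19 % of target, so something probably stands between them. The zero of the scale is the symmetric chain: substrate to intermediate to target, both steps assumed to share one constant, with no side loss. Each flask then needs a single number, its clock, the constant times the time, summed over the stretches at each temperature. The fraction of target is one minus (one plus the clock) times e to the minus clock. The clocks are 0.313 for alpha, 12.2 for zeta and 4.26 for epsilon.

The weak link is the assumption of no side loss. Amber's clock of 0.942 gives 24.3 %, yet the reading is lower, at 19 %. Reading over symmetric value is the capture, 0.783, a ratio that carries the scatter of one reading. Carried unchanged, it gives 3.13 % in alpha, 78.3 % in zeta and 72.5 % in epsilon, so this reckoning commits to zeta.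

The forecast, which differs from this reckoning in its figures, also names zeta, with 4 % in alpha, 97 % in zeta and 77 % in epsilon, and calls zeta “nearly complete, assuming no side loss”.

The flasks give zeta as highest: 83.0 % in zeta, 5.68 % in alpha and 68.7 % in epsilon.

    intermediate → target (k = 0.900 h⁻¹, Ea = 98.0 kJ mol⁻¹)
    crystals ⇌ target, rate k2*(cs2 - [target]) while solid is left; crystals form when [target] > cs2 (solubility = 1.80 mM, k = 76.0 h⁻¹)
    substrate + intermediate → side product (k = 3.20 L mol⁻¹ h⁻¹, Ea = 80.0 kJ mol⁻¹)
    substrate ⇌ intermediate (K = 2.40, k = 0.900 h⁻¹, Ea = 112 kJ mol⁻¹, ΔH = −23.0 kJ mol⁻¹)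
    (constants at 50 °C)

Beside its target, zeta holds 16.7 % of side product at 12.0 h, each unit of it counted as two. Zeta's own capture, its target over the symmetric value, is 0.830, against 0.783 read from amber. For a flask like alpha kept at 40 °C the clock reckons to 3.02, where the capture gives 62.9 %, and that flask holds 62.3 % of target.

The earlier runs and the new flask are calculated on assumed constants.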